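**Retrosynthetic overview**
- The target comes from a ten-membered 8-hydroxy-9-silyloxy lactone by C8 methacryloylation, silyl-to-acetyl exchange at O9 and a final SeO2 oxidation of the C14 methyl.
- The ten-membered ring is formed last, by making C8–C9 from two aldehyde carbons: the enal carbon C9 is turned into a nucleophile (γ-siloxyallylchromium) and adds to the C8 aldehyde, setting C8, C9 and the 1(10) alkene.
- The trans γ-lactone with its C8 formyl group comes from translactonization and oxidation of an indium Barbier adduct; C6–C7 is made from an epoxy dialdehyde and 3-(bromomethyl)furan-2(5H)-one, setting C6 and C7.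
- The oxirane is formed first, by Sharpless epoxidation of nerol (sets C4, C5); SeO2 oxidation of the E-methyl supplies the C9 aldehyde.
- Ring order: oxirane, then γ-lactone, then ten-membered carbocycle.

Assumption: germacrane numbering is used for the macrocycles (C1–C10 ring, C11–C13 lactone carbons, C14 on C10, C15 on C4); the SMILES strings define the configurations, and operations telescoped in one flask count as one step.

Step 1
Reactants: 1 nerol ((2Z)-3,7-dimethylocta-2,6-dien-1-ol)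
Product: 2 [(2S,3R)-3-methyl-3-(4-methylpent-3-en-1-yl)oxiran-2-yl]methanol
Conditions: Ti(OiPr)4 (10 mol%), L-(+)-diethyl tartrate (12 mol%), t-BuOOH, 4 Å molecular sieves, CH2Cl2, −20 °C
Reagents that add atoms: tert-butyl hydroperoxide, CC(C)(C)OO
Why: Sharpless asymmetric epoxidation, in which the L-(+)-tartrate titanium catalyst delivers oxygen to one face of the Z-allylic alcohol and so sets C4 (R) and C5 (S) of the target as the cis-epoxide.

Step 2
Reactants: 2 [(2S,3R)-3-methyl-3-(4-methylpent-3-en-1-yl)oxiran-2-yl]methanol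
Product: 3 [(2S,3R)-3-[(3E)-5-hydroxy-4-methylpent-3-en-1-yl]-3-methyloxiran-2-yl]methanol
Conditions: SeO2 (0.2 equiv), t-BuOOH (2 equiv), CH2Cl2, rt
Reagents that add atoms: selenium dioxide, O=[Se]=O (transfers the oxygen); tert-butyl hydroperoxide, CC(C)(C)OO (re-oxidises selenium)
Why: Riley-type SeO2 allylic oxidation (ene reaction then [2,3]-sigmatropic shift) hydroxylates only the E-methyl of the electron-rich trisubstituted alkene, and this carbon becomes C9.

Step 3
Reactants: 3 [(2S,3R)-3-[(3E)-5-hydroxy-4-methylpent-3-en-1-yl]-3-methyloxiran-2-yl]methanol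
Product: 4 (2R,3R)-3-methyl-3-[(3E)-4-methyl-5-oxopent-3-en-1-yl]oxirane-2-carbaldehyde
Conditions: TEMPO (cat.), PhI(OAc)2 (2.4 equiv), CH2Cl2, rt
Reagents that add atoms: none
Why: Oxoammonium (TEMPO/PhI(OAc)2) oxidation takes both primary alcohols to aldehydes under near-neutral conditions that leave the epoxide and both stereocentres untouched.

Step 4
Reactants: 5 tulipalin A (3-methylideneoxolan-2-one)
Product: 6 3-(bromomethyl)furan-2(5H)-one
Conditions: NBS, AIBN (cat.), PhCF3, 80 °C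
Reagents that add atoms: N-bromosuccinimide, O=C1CCC(=O)N1Br
Why: Wohl–Ziegler allylic bromination, in which the allyl radical formed at the ring CH2 is brominated at the exocyclic terminus to give the conjugated endocyclic alkene.

Step 5
Reactants: 4 (2R,3R)-3-methyl-3-[(3E)-4-methyl-5-oxopent-3-en-1-yl]oxirane-2-carbaldehyde; 6 3-(bromomethyl)furan-2(5H)-one
Product: 8 (4R)-4-[(S)-hydroxy{(2S,3R)-3-methyl-3-[(3E)-4-methyl-5-oxopent-3-en-1-yl]oxiran-2-yl}methyl]-3-methylideneoxolan-2-one, via allylindium sesquibromide 7 (not isolated)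
Conditions: In powder, THF/H2O (1:1), 0 °C to rt
Reagents that add atoms: none
Why: Indium Barbier allylation, in which the butenolide β-carbon (C7) attacks as a nucleophile through a closed chair whose ring-locked geometry puts C8 equatorial (C6/C7 anti), the epoxy aldehyde is attacked in the Felkin–Anh sense with the epoxide C–O bond anti to the incoming carbon (C5/C6 anti), and the less electrophilic α-branched enal is left alone.

Step 6
Reactants: 8 (4R)-4-[(S)-hydroxy{(2S,3R)-3-methyl-3-[(3E)-4-methyl-5-oxopent-3-en-1-yl]oxiran-2-yl}methyl]-3-methylideneoxolan-2-one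
Product: 10 (2S,3S)-4-methylidene-2-{(2S,3R)-3-methyl-3-[(3E)-4-methyl-5-oxopent-3-en-1-yl]oxiran-2-yl}-5-oxooxolane-3-carbaldehyde, via hydroxymethyl lactone 9 (not isolated)
Conditions: DBU (0.1 equiv), CH2Cl2, 0 °C; then AcOH (0.1 equiv), TEMPO (cat.), PhI(OAc)2, rt
Reagents that add atoms: none
Why: Base-catalysed translactonization (intramolecular transesterification) moves the acyl group from the primary O8 to the secondary O6 to give the more substituted trans lactone 9, and the freed primary alcohol is oxidised at once by the primary-selective TEMPO/PhI(OAc)2 method without base that could epimerise C7 or shift the exocyclic alkene.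

Step 7
Reactants: 10 (2S,3S)-4-methylidene-2-{(2S,3R)-3-methyl-3-[(3E)-4-methyl-5-oxopent-3-en-1-yl]oxiran-2-yl}-5-oxooxolane-3-carbaldehyde
Product: 13 (1(10)Z,4R,5S,6S,7R,8S,9R)-4,5-epoxy-8-hydroxy-9-(triethylsilyloxy)germacra-1(10),11(13)-dien-12,6-olide, via siloxyallylchromium dichloride 11 (not isolated), via chromium alkoxide 12 (not isolated)
Conditions: CrCl2 (4 equiv), Et3SiCl (1.2 equiv), THF/DMF (10:1), 0.003 M, rt, syringe-pump addition of 10; aqueous work-up
Reagents that add atoms: chlorotriethylsilane, CC[Si](Cl)(CC)CC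
Why: Proposed new method: divalent chromium with Et3SiCl reduces only the enal to the γ-siloxyallylchromium 11, whose former aldehyde carbon C9 is now nucleophilic and adds to the C8 aldehyde through a closed chair (Cr–O8–C8–C9–C10–C1) to close the ten-membered ring; the E siloxy group and C7 sit equatorial (8,9-anti), the tether can only span the chair on the face away from H8, which puts C2 axial (ring-cis 1(10) alkene) and C6 gauche to the forming bond with H7 beside the siloxy group (8S,9R relative to 7R), and O9 leaves silylated while O8 stays on trivalent chromium as 12 until work-up, so the two oxygens are differentiated; the closest known reactions are the intermolecular CrCl2/chlorosilane cross-pinacol-type coupling of enals with aldehydes and Nozaki–Hiyama–Kishi allylations that close ten-membered rings.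

Step 8
Reactants: 13 (1(10)Z,4R,5S,6S,7R,8S,9R)-4,5-epoxy-8-hydroxy-9-(triethylsilyloxy)germacra-1(10),11(13)-dien-12,6-olide
Product: 14 (1(10)Z,4R,5S,6S,7S,8S,9R)-4,5-epoxy-8-(methacryloyloxy)-9-(triethylsilyloxy)germacra-1(10),11(13)-dien-12,6-olide
Conditions: methacrylic anhydride, Et3N, DMAP (cat.), CH2Cl2, 0 °C to rt
Reagents that add atoms: methacrylic anhydride, C=C(C)C(=O)OC(=O)C(C)=C
Why: DMAP-catalysed acylation of the only free hydroxyl (O8) with retention at C8; the 7S descriptor is a priority change caused by silicon, not an inversion.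

Step 9
Reactants: 14 (1(10)Z,4R,5S,6S,7S,8S,9R)-4,5-epoxy-8-(methacryloyloxy)-9-(triethylsilyloxy)germacra-1(10),11(13)-dien-12,6-olide
Product: 16 (1(10)Z,4R,5S,6S,7R,8S,9R)-9-acetoxy-4,5-epoxy-8-(methacryloyloxy)germacra-1(10),11(13)-dien-12,6-olide, via C9 alcohol 15 (not isolated)
Conditions: Et3N·3HF, MeCN, rt; then pyridine, Ac2O, DMAP (cat.), 0 °C
Reagents that add atoms: acetic anhydride, CC(=O)OC(C)=O
Why: Fluoride desilylation under buffered, non-basic conditions (no acyl migration, epoxide inert at rt) followed in the same flask by DMAP-catalysed acetylation of O9, both with retention.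

Step 10
Reactants: 16 (1(10)Z,4R,5S,6S,7R,8S,9R)-9-acetoxy-4,5-epoxy-8-(methacryloyloxy)germacra-1(10),11(13)-dien-12,6-olide
Product: 18 (1(10)E,4R,5S,6S,7R,8S,9R)-9-acetoxy-4,5-epoxy-8-(methacryloyloxy)-14-oxogermacra-1(10),11(13)-dien-12,6-olide, via C14 alcohol 17 (not isolated)
Conditions: SeO2 (0.5 equiv), t-BuOOH (3 equiv), CH2Cl2, rt; then filter, MnO2, CH2Cl2, rt
Reagents that add atoms: selenium dioxide, O=[Se]=O (transfers the oxygen); tert-butyl hydroperoxide, CC(C)(C)OO (re-oxidises selenium)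
Why: SeO2 allylic oxidation (ene reaction then [2,3] shift) attacks the only electron-rich alkene at the C14 methyl (C9–H is a deactivated acetoxy methine) and returns the alkene with C14 trans to C2, and MnO2 oxidises the allylic alcohol to the enal; the change from Z to E is only a priority change.

**Compound list**
1 | nerol, (2Z)-3,7-dimethylocta-2,6-dien-1-ol | OC/C=C(/C)CCC=C(C)C | starting material
2 | [(2S,3R)-3-methyl-3-(4-methylpent-3-en-1-yl)oxiran-2-yl]methanol | OC[C@@H]1O[C@]1(C)CCC=C(C)C | intermediate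
3 | [(2S,3R)-3-[(3E)-5-hydroxy-4-methylpent-3-en-1-yl]-3-methyloxiran-2-yl]methanol | OC[C@@H]1O[C@]1(C)CC/C=C(\C)CO | intermediate
4 | (2R,3R)-3-methyl-3-[(3E)-4-methyl-5-oxopent-3-en-1-yl]oxirane-2-carbaldehyde | O=C[C@@H]1O[C@]1(C)CC/C=C(\C)C=O | intermediate
5 | tulipalin A, 3-methylideneoxolan-2-one | C=C1CCOC1=O | starting material
6 | 3-(bromomethyl)furan-2(5H)-one | BrCC1=CCOC1=O | intermediate
7 | tris[(2-oxo-2,5-dihydrofuran-3-yl)methyl]diindium tribromide (allylindium sesquibromide R3In2Br3, drawn as R2InBr·RInBr2) | O=C1OCC=C1C[In](Br)CC1=CCOC1=O.O=C1OCC=C1C[In](Br)Br | intermediate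
8 | (4R)-4-[(S)-hydroxy{(2S,3R)-3-methyl-3-[(3E)-4-methyl-5-oxopent-3-en-1-yl]oxiran-2-yl}methyl]-3-methylideneoxolan-2-one | O[C@H]([C@@H]1O[C@]1(C)CC/C=C(\C)C=O)[C@H]1COC(=O)C1=C | intermediate
9 | (4R,5S)-4-(hydroxymethyl)-3-methylidene-5-{(2S,3R)-3-methyl-3-[(3E)-4-methyl-5-oxopent-3-en-1-yl]oxiran-2-yl}oxolan-2-one | OC[C@H]1C(=C)C(=O)O[C@@H]1[C@@H]1O[C@]1(C)CC/C=C(\C)C=O | intermediate
10 | (2S,3S)-4-methylidene-2-{(2S,3R)-3-methyl-3-[(3E)-4-methyl-5-oxopent-3-en-1-yl]oxiran-2-yl}-5-oxooxolane-3-carbaldehyde | O=C[C@H]1C(=C)C(=O)O[C@@H]1[C@@H]1O[C@]1(C)CC/C=C(\C)C=O | intermediate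
11 | γ-siloxyallylchromium dichloride from 10: (2S,3S)-2-{(2S,3R)-3-[(4E)-3-(dichlorochromio)-4-methyl-5-(triethylsilyloxy)pent-4-en-1-yl]-3-methyloxiran-2-yl}-4-methylidene-5-oxooxolane-3-carbaldehyde (trivalent chromium on C1, that centre not fixed) | O=C[C@H]1C(=C)C(=O)O[C@@H]1[C@@H]1O[C@]1(C)CCC([Cr](Cl)Cl)/C(C)=C/O[Si](CC)(CC)CC | intermediate
12 | dichlorochromium 8-alkoxide of 13 | Cl[Cr](Cl)O[C@H]1[C@H]2C(=C)C(=O)O[C@@H]2[C@@H]2O[C@]2(C)CC/C=C(/C)[C@H]1O[Si](CC)(CC)CC | intermediate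
13 | (1(10)Z,4R,5S,6S,7R,8S,9R)-4,5-epoxy-8-hydroxy-9-(triethylsilyloxy)germacra-1(10),11(13)-dien-12,6-olide | O[C@H]1[C@H]2C(=C)C(=O)O[C@@H]2[C@@H]2O[C@]2(C)CC/C=C(/C)[C@H]1O[Si](CC)(CC)CC | intermediate
14 | (1(10)Z,4R,5S,6S,7S,8S,9R)-4,5-epoxy-8-(methacryloyloxy)-9-(triethylsilyloxy)germacra-1(10),11(13)-dien-12,6-olide | C=C(C)C(=O)O[C@H]1[C@H]2C(=C)C(=O)O[C@@H]2[C@@H]2O[C@]2(C)CC/C=C(/C)[C@H]1O[Si](CC)(CC)CC | intermediate
15 | (1(10)Z,4R,5S,6S,7R,8S,9R)-4,5-epoxy-9-hydroxy-8-(methacryloyloxy)germacra-1(10),11(13)-dien-12,6-olide | C=C(C)C(=O)O[C@H]1[C@H]2C(=C)C(=O)O[C@@H]2[C@@H]2O[C@]2(C)CC/C=C(/C)[C@H]1O | intermediate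
16 | (1(10)Z,4R,5S,6S,7R,8S,9R)-9-acetoxy-4,5-epoxy-8-(methacryloyloxy)germacra-1(10),11(13)-dien-12,6-olide | C=C(C)C(=O)O[C@H]1[C@H]2C(=C)C(=O)O[C@@H]2[C@@H]2O[C@]2(C)CC/C=C(/C)[C@H]1OC(C)=O | intermediate
17 | (1(10)Z,4R,5S,6S,7R,8S,9R)-9-acetoxy-4,5-epoxy-14-hydroxy-8-(methacryloyloxy)germacra-1(10),11(13)-dien-12,6-olide | C=C(C)C(=O)O[C@H]1[C@H]2C(=C)C(=O)O[C@@H]2[C@@H]2O[C@]2(C)CC/C=C(/CO)[C@H]1OC(C)=O | intermediate
18 | (1(10)E,4R,5S,6S,7R,8S,9R)-9-acetoxy-4,5-epoxy-8-(methacryloyloxy)-14-oxogermacra-1(10),11(13)-dien-12,6-olide (CNP0121379.1) | C=C(C)C(=O)O[C@H]1[C@H]2C(=C)C(=O)O[C@@H]2[C@@H]2O[C@]2(C)CC/C=C(/C=O)[C@H]1OC(C)=O | target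

**Step count and risks**
Total: 10 steps. Longest linear sequence: 9 steps (steps 1–3 and 5–10; step 4 makes the C5 reagent).

Most likely to fail, step 7 (chromium macrocyclization). The allylchromium may instead attack through C1 to give an eight-membered ring, the facial selectivity at C8 rests on a transition-state model, and the Lewis-acidic chromium/chlorosilane medium may open the epoxide. Fallback, from 10 back to 18: change from an allylmetal addition to a ketyl pinacol coupling. SmI2 (THF, −78 °C, high dilution) would give (1(10)E,4R,5S,6S,7R,8S,9R)-4,5-epoxy-8,9-dihydroxygermacra-1(10),11(13)-dien-12,6-olide F7, in which the enal geometry is kept (ring-trans 1(10) alkene). Acetylation of the less hindered allylic C9 hydroxyl (Ac2O, 2,4,6-collidine, −40 °C) gives the 9-acetate F8, and methacrylic anhydride/DMAP gives the 8-methacrylate F9. The SeO2/t-BuOOH then MnO2 oxidation of step 10 puts oxygen on C14 through the [2,3] shift, which resets the 1(10) geometry, so the sequence rejoins at 18.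

Second, step 6 (translactonization and oxidation). The acyl shift may stop at an equilibrium mixture, the freed C8 alkoxide may open the epoxide, and the β-formyl lactone 10 epimerises or isomerises easily. Fallback, from 4 back to 9: avoid the acyl shift with a geometrically defined allylboronate. Methyl (2Z)-4-[(tert-butyldimethylsilyl)oxy]-2-[(4,4,5,5-tetramethyl-1,3,2-dioxaborolan-2-yl)methyl]but-2-enoate F5 is made from methyl 4-(tert-butyldimethylsilyloxy)but-2-ynoate by i-Bu2AlH/HMPA hydroalumination and trapping with 2-(iodomethyl)-4,4,5,5-tetramethyl-1,3,2-dioxaborolane. It adds thermally to the epoxy aldehyde of 4 through a closed chair and lactonises directly onto O6 to give the trans lactone silyl ether F6. HF·pyridine then frees alcohol 9, which is oxidised to 10 as in the second half of step 6.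

Third, step 5 (Barbier on the dialdehyde). The reagent must choose the epoxy aldehyde over the enal and give the anti, Felkin adduct. Fallback, from 2 back to 10: form the C–C bond before the allylic oxidation. TEMPO/PhI(OAc)2 oxidises 2 to (2R,3R)-3-methyl-3-(4-methylpent-3-en-1-yl)oxirane-2-carbaldehyde F1, which has a single aldehyde. Indium coupling with 6 gives the adduct F2, and DBU-catalysed translactonization gives the hydroxymethyl lactone F3. SeO2/t-BuOOH hydroxylates the E-methyl to give the diol F4, and TEMPO/PhI(OAc)2 oxidises both primary alcohols to reach 10.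

**Further compounds**
F1 | step 5 | (2R,3R)-3-methyl-3-(4-methylpent-3-en-1-yl)oxirane-2-carbaldehyde | O=C[C@@H]1O[C@]1(C)CCC=C(C)C
F2 | step 5 | (4R)-4-[(S)-hydroxy{(2S,3R)-3-methyl-3-(4-methylpent-3-en-1-yl)oxiran-2-yl}methyl]-3-methylideneoxolan-2-one | O[C@H]([C@@H]1O[C@]1(C)CCC=C(C)C)[C@H]1COC(=O)C1=C
F3 | step 5 | (4R,5S)-4-(hydroxymethyl)-3-methylidene-5-[(2S,3R)-3-methyl-3-(4-methylpent-3-en-1-yl)oxiran-2-yl]oxolan-2-one | OC[C@H]1C(=C)C(=O)O[C@@H]1[C@@H]1O[C@]1(C)CCC=C(C)C
F4 | step 5 | (4R,5S)-4-(hydroxymethyl)-5-{(2S,3R)-3-[(3E)-5-hydroxy-4-methylpent-3-en-1-yl]-3-methyloxiran-2-yl}-3-methylideneoxolan-2-one | OC[C@H]1C(=C)C(=O)O[C@@H]1[C@@H]1O[C@]1(C)CC/C=C(\C)CO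
F5 | step 6 | methyl (2Z)-4-[(tert-butyldimethylsilyl)oxy]-2-[(4,4,5,5-tetramethyl-1,3,2-dioxaborolan-2-yl)methyl]but-2-enoate | COC(=O)/C(CB1OC(C)(C)C(C)(C)O1)=C\CO[Si](C)(C)C(C)(C)C
F6 | step 6 | (4R,5S)-4-{[(tert-butyldimethylsilyl)oxy]methyl}-3-methylidene-5-{(2S,3R)-3-methyl-3-[(3E)-4-methyl-5-oxopent-3-en-1-yl]oxiran-2-yl}oxolan-2-one | CC(C)(C)[Si](C)(C)OC[C@H]1C(=C)C(=O)O[C@@H]1[C@@H]1O[C@]1(C)CC/C=C(\C)C=O
F7 | step 7 | (1(10)E,4R,5S,6S,7R,8S,9R)-4,5-epoxy-8,9-dihydroxygermacra-1(10),11(13)-dien-12,6-olide | O[C@H]1[C@H]2C(=C)C(=O)O[C@@H]2[C@@H]2O[C@]2(C)CC/C=C(\C)[C@H]1O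
F8 | step 7 | (1(10)E,4R,5S,6S,7R,8S,9R)-9-acetoxy-4,5-epoxy-8-hydroxygermacra-1(10),11(13)-dien-12,6-olide | O[C@H]1[C@H]2C(=C)C(=O)O[C@@H]2[C@@H]2O[C@]2(C)CC/C=C(\C)[C@H]1OC(C)=O
F9 | step 7 | (1(10)E,4R,5S,6S,7R,8S,9R)-9-acetoxy-4,5-epoxy-8-(methacryloyloxy)germacra-1(10),11(13)-dien-12,6-olide | C=C(C)C(=O)O[C@H]1[C@H]2C(=C)C(=O)O[C@@H]2[C@@H]2O[C@]2(C)CC/C=C(\C)[C@H]1OC(C)=O
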